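**Remarks on the chemistry**

- Configuration: the target is (4S,6S,10S), with C10 cis to C7 across C8=C9 (E by the sequence rule) and the C4 and C6 oxygens anti along the ring. (S)-Linalool has the same spatial arrangement at its carbinol carbon as C10 when its vinyl group becomes C9.
- Temporary centres: C8 and C9 in compounds 21–33 are carried as mixtures, because both become trigonal in step 19. Their SMILES carry no configuration at these two atoms.
- Assumption: (S)-linalool is taken to be available in high enantiomeric purity.

## Structural features

Numbering: C1–C10 run round the carbocycle (C1 the dihydrofuran CH2, C2=C3 the enol ether, C4 the methyl carbinol, C5 a CH2, C6 the acetoxy carbon, C7 and C8 the butenolide β- and γ-carbons, C9 the exocyclic CH, C10 the quaternary ether carbon). C11, C12 and C13 are the butenolide α-carbon, its carbonyl and the acetoxymethyl carbon.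

The target has three rings. A ten-membered carbocycle is bridged by an oxygen between C3 and C10, which makes a 2,3-dihydrofuran (O, C10, C1, C2, C3) and a nine-membered ring through oxygen. It is fused along C7–C8 to a butenolide whose γ-carbon carries the exocyclic C8=C9 bond, an enol lactone cross-conjugated with C7=C11. The three stereocentres are not bonded to each other: quaternary C10 (O, CH3), the tertiary carbinol C4 on the enol ether carbon C3, and the allylic acetate carbon C6. C4 and C6 are 1,3-related, and C4 and C10 are 1,3-related across the ring oxygen.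

The enol ether with its tertiary allylic alcohol is acid-labile. The enol lactone and the C13 acetate are sensitive to base, nucleophiles and reductants, because any carbanion character at C11 expels a leaving group on C13. The C4 hydroxyl and the C6 oxygen form a retro-aldol pair. The real difficulty is closing the medium ring while setting C4 relative to C10 and obtaining the C8=C9 geometry, which an open-chain alkylidene butenolide with a C7 substituent would not favour.

The key step uses two facts. C4–OH is β to the C6 oxygen, so C4–C5 is an aldol bond. The corresponding C4 ketone is the acetyl group of a 5-acetyl-2,3-dihydrofuran, whose ring oxygen sits α to the carbonyl and can chelate a metal, while the tether anchored at C10 defines the face of attack.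

## Logic of the disconnections

**34 ⇒ 32 (via 33).** The C8=C9 π bond is cut by retro-addition of water, putting OH on C9 and H on C8. The ring itself allows only the geometry with C10 cis to C7, so the alkene is best formed last and inside the ring. The C9 oxygen is what an aldol union at C8–C9 leaves behind, so no late oxidation at C8 is needed. The forward step needs a C9 leaving group that clearly outranks the C13 acetate, and only brief base contact for 34.

**32 ⇒ 31 ⇒ 30 ⇒ 29.** The acyl C–O bonds at C13 and C6 and the two Si–O bonds are cut. C13 must stay a silyl ether through all enolate and electron-transfer chemistry. C6–OH is capped as soon as it exists, so the lactone acyl group cannot migrate to it. The demands are primary-over-hindered-secondary selectivity (31 → 32) and a tertiary C4–OH that stays free.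

**29 ⇒ 27.** The C6–H bond is cut. C6 is 1,3 to the C4 carbinol, so its configuration can come from hydroxyl-directed hydride delivery. This returns the aldol retron. The forward step must be anti-selective, 1,2-selective, and mild enough for the enol ether.

**27 ⇒ 24.** The C4–C5 bond is cut, which opens the ten-membered ring and removes the C4 stereocentre. 24 differs from the barest form of this precursor in three ways:
- C9 keeps the oxygen from the fragment union as a triethylsilyl ether, a spectator in the ring closure.
- C13 is a silyl ether.
- C8 is left without defined configuration, since it is epimerisable.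

The carbon skeleton, the bond formed and the ring closed are unchanged. The forward step must generate a regiodefined enolate at C5 without reducing the keto-butenolide, and must add to the chelated face of the C4 ketone.

**24 ⇒ 22.** C5–Br and C6=O are traced to an enol ether. A bromo ketone could not survive the base used to join the fragments. The forward step must brominate the 2-ethoxydiene and leave the acetyl-deactivated ring enol ether alone.

**22 ⇒ 19 + 13.** C8–C9 is cut as a vinylogous aldol bond. C9 is neopentyl, so carbonyl addition is the only practical way to make this bond. The cut gives two fragments of similar size. The forward step needs γ-selectivity, aldehyde-over-ketone selectivity, and capture of the alkoxide before it reverts; no stereocontrol is needed.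

**13 ⇒ 12 ⇒ 9 + 10; 9 ⇒ 7 ⇒ 6 ⇒ 4 ⇒ 3 ⇒ 1.** C3–C4 is cut at the lactone stage. The acyl dihydrofuran must exist before the butenolide is attached, because making the enol phosphate of 9 needs a strong base that a butenolide would not tolerate. The remaining cuts are C=C cleavages of 1: its vinyl group supplies C9, its prenyl chain supplies C1–C3, and its carbinol carbon is C10. The demands are selective ozonolysis and a C9 protecting group that leaves in the work-up that unmasks the ketone.

**19 ⇒ 18 + 10; 18 ⇒ 17 ⇒ 16 ⇒ 14.** C6–C7 is cut as a cross-coupling bond and C11–C13 as a formylation bond. Both acetyl units of the target then come from 10. The bromide at C7 must survive reduction and silylation.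

## Other disconnections considered

**Alternative 1:** The cut is C9–C10. In the forward step, CrCl2 (divalent chromium) with catalytic NiCl2 would convert the (E)-iodomethylene butenolide A2 into a vinylchromium (trivalent chromium) species. This would add to the C10 methyl ketone and close the ring to the tertiary carbinol A1.
- In favour: the alkene geometry is fixed before cyclisation by anti iodolactonisation. C8 is already trigonal, so there is no acidic γ-hydrogen. Both acetates are in place, and the organochromium reagent is non-basic.
- Against: vinylchromium additions to ketones are far slower than to aldehydes. The C10 configuration would rest only on the conformation of a flexible chain, with the acetonide several atoms away. The dihydrofuran would still have to be made from A1 (acetonide removal, C3 oxidation, hemiketalisation with C10–OH, dehydration toward C2) next to an enol lactone and two acetates.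
- Comparison: on alkene geometry and on avoiding a C–H-acidic, reducible cyclisation substrate, this plan is the better one. On ring closure as such, the two are equal (carbonyl addition at high dilution). On stereocontrol at the new carbinol, the chosen plan is better, because chelation and the C10 tether act together. On step count, the extra dihydrofuran steps after A1 would probably cancel the saving of the late elimination.

**Alternative 2:** The cut is O–C10 of the dihydrofuran. In the forward step, Ni(cod)2 (zerovalent nickel) with BINAP (the enantiomer giving the drawn C10 configuration) would open the C2–C10 bond of the vinylcyclopropyl ketone A4 to an allylnickel enolate. The enolate oxygen would close on C10 to give A3.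
- In favour: C10 is set by a catalyst, not taken from the chiral pool. Both cyclopropane diastereomers converge on one allyl intermediate. C4 is already in place.
- Against: it is a fragment synthesis and leaves the ten-membered ring unsolved. A cyclopropane with a single acyl group is weakly activated. Ligand control of a methyl/alkyl quaternary C–O centre is uncertain and must cooperate with the C4 centre. The vinyl group of A3 would have to be cleaved to C9 beside an electron-rich enol ether.
- Comparison: it is the better plan for catalytic control of C10 and equal in providing the 2-methyl dihydrofuran. It is weaker in that C4 needs its own asymmetric step and another macrocyclisation must still be found, so the route would be longer.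

**Alternative 3:** The cut is C1–C10, with C3–C8 reconnected. In the forward step, the potassium alkoxide of A6 (KH, 18-crown-6) would undergo an anionic oxy-Cope shift, expanding the cyclohexane to the ten-membered ketone A5.
- In favour: there is no macrocyclisation entropy. The enol lactone and its geometry come from the ordered transition state. C10 comes by chirality transfer from the enol ether geometry.
- Against: A6 has three contiguous fully substituted carbons (C3, C4, C8), one of them bearing the lactone oxygen. The C3 alkoxide could attack the lactone under the strongly basic conditions. A5 still needs desilylation at C10 and cyclodehydration onto the C3 ketone to form the enol ether.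
- Comparison: on robustness of ring formation and on alkene geometry this plan is the better one, and on relay of configuration to C10 it is at least equal. On precursor length, base tolerance and the steps after the key step, the chosen plan is better.

Key step: step 14

## Route

Step 1
Reactants: 1 (S)-linalool
Product: 3 (5S)-5-methyl-5-vinyltetrahydrofuran-2-ol (anomer mixture), via hydroxy aldehyde 2 (not isolated)
Conditions: O3 (1 equiv, Sudan Red 7B end point), CH2Cl2–MeOH, −78 °C; Me2S, −78 °C → rt
Reagents that add atoms: ozone, [O-][O+]=O
Why: Chemoselective ozonolysis: the electron-rich trisubstituted alkene reacts far faster than the vinyl group, which is deactivated by the allylic oxygen. The hydroxy aldehyde 2 closes to the five-membered lactol, and the carbinol carbon (later C10) is untouched.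

Step 2
Reactants: 3 (5S)-5-methyl-5-vinyltetrahydrofuran-2-ol
Product: 4 (S)-5-methyl-5-vinyldihydrofuran-2(3H)-one
Conditions: TEMPO (10 mol %), PhI(OAc)2, CH2Cl2, rt
Reagents that add atoms: none
Why: Oxoammonium oxidation of a lactol to the γ-lactone. The tertiary oxygen is tied up in the ring, so no allylic transposition can occur, and the vinyl group is inert.

Step 3
Reactants: 4 (S)-5-methyl-5-vinyldihydrofuran-2(3H)-one
Product: 6 (S)-5-(hydroxymethyl)-5-methyldihydrofuran-2(3H)-one, via lactone aldehyde 5 (not isolated)
Conditions: O3, CH2Cl2–MeOH, −78 °C; NaBH4, −78 → 0 °C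
Reagents that add atoms: ozone, [O-][O+]=O
Why: Ozonolysis of the remaining vinyl group gives the C9 aldehyde 5, which NaBH4 reduces in the same flask. The γ-lactone is not opened at 0 °C over a short time, and C10 is unaffected.

Step 4
Reactants: 6 (S)-5-(hydroxymethyl)-5-methyldihydrofuran-2(3H)-one
Product: 7 (S)-5-methyl-5-{[(triethylsilyl)oxy]methyl}dihydrofuran-2(3H)-one
Conditions: Et3SiCl, imidazole, CH2Cl2, 0 °C → rt
Reagents that add atoms: chlorotriethylsilane, CC[Si](Cl)(CC)CC
Why: Standard silylation of a primary alcohol. The labile triethylsilyl group is chosen because the acidic work-up of step 6 should remove it.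

Step 5
Reactants: 7 (S)-5-methyl-5-{[(triethylsilyl)oxy]methyl}dihydrofuran-2(3H)-one
Product: 9 diphenyl (S)-5-methyl-5-{[(triethylsilyl)oxy]methyl}-4,5-dihydrofuran-2-yl phosphate, via potassium enolate 8 (not isolated)
Conditions: KN(SiMe3)2, (PhO)2P(O)Cl, DMPU, THF, −78 °C
Reagents that add atoms: diphenyl chlorophosphate, O=P(Cl)(Oc1ccccc1)Oc1ccccc1
Why: Lactone enolisation with O-phosphorylation in situ (ketene acetal phosphate formation). Generating enolate 8 in the presence of the chlorophosphate suppresses Claisen self-condensation; C2–H2 is the only acidic site and there is no β-leaving group.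

Step 6
Reactants: 9 diphenyl (S)-5-methyl-5-{[(triethylsilyl)oxy]methyl}-4,5-dihydrofuran-2-yl phosphate; 10 tributyl(1-ethoxyvinyl)stannane
Product: 12 (S)-1-[5-(hydroxymethyl)-5-methyl-4,5-dihydrofuran-2-yl]ethan-1-one, via ethoxyvinyl dihydrofuran 11 (not isolated)
Conditions: Pd(PPh3)4 (10 mol %), LiCl, THF, 65 °C; then 1 M HCl, THF, 0 °C
Reagents that add atoms: water, O
Why: Stille coupling of a lactone-derived ketene acetal phosphate forms C3–C4, with LiCl assisting the exchange at palladium. Dilute acid protonates the terminal CH2 of the 2-ethoxydiene 11 and releases the acetyl group, which then deactivates the ring enol ether toward acid. The same acid cleaves the primary triethylsilyl ether.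

Step 7
Reactants: 12 (S)-1-[5-(hydroxymethyl)-5-methyl-4,5-dihydrofuran-2-yl]ethan-1-one
Product: 13 (S)-5-acetyl-2-methyl-2,3-dihydrofuran-2-carbaldehyde
Conditions: Dess–Martin periodinane, NaHCO3, CH2Cl2, 0 °C → rt
Reagents that add atoms: none
Why: Buffered Dess–Martin oxidation of a neopentyl primary alcohol. The aldehyde has no α-hydrogen, so it can neither enolise nor epimerise.

Step 8
Reactants: 14 tetronic acid
Product: 16 4-bromo-2-oxo-2,5-dihydrofuran-3-carbaldehyde, via bromo iminium salt 15 (not isolated)
Conditions: PBr3, DMF, CHCl3, 0 → 60 °C; then ice–water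
Reagents that add atoms: N,N-dimethylformamide, CN(C)C=O; phosphorus tribromide, BrP(Br)Br; water, O
Why: Vilsmeier–Haack–Arnold haloformylation of a cyclic 1,3-dicarbonyl compound. The bromoiminium reagent formylates the enol carbon (C11) and turns the enol oxygen on C7 into a vinylogous acyl bromide, as with 4-hydroxycoumarins and 4-hydroxypyranones. Iminium 15 is hydrolysed on work-up.

Step 9
Reactants: 16 4-bromo-2-oxo-2,5-dihydrofuran-3-carbaldehyde
Product: 17 4-bromo-3-(hydroxymethyl)furan-2(5H)-one
Conditions: NaBH4, CeCl3·7H2O, MeOH–THF, −78 °C
Reagents that add atoms: none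
Why: Luche 1,2-reduction: at −78 °C the cerium-activated aldehyde is reduced faster than hydride or methanol can add to C7 and displace bromide.

Step 10
Reactants: 17 4-bromo-3-(hydroxymethyl)furan-2(5H)-one
Product: 18 4-bromo-3-{[(tert-butyldimethylsilyl)oxy]methyl}furan-2(5H)-one
Conditions: t-BuMe2SiOTf, 2,6-lutidine, CH2Cl2, −78 °C
Reagents that add atoms: tert-butyldimethylsilyl trifluoromethanesulfonate, CC(C)(C)[Si](C)(C)OS(=O)(=O)C(F)(F)F
Why: Silylation with a non-nucleophilic base, which avoids addition–elimination of an amine at the vinylogous acyl bromide.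

Step 11
Reactants: 18 4-bromo-3-{[(tert-butyldimethylsilyl)oxy]methyl}furan-2(5H)-one; 10 tributyl(1-ethoxyvinyl)stannane
Product: 19 3-{[(tert-butyldimethylsilyl)oxy]methyl}-4-(1-ethoxyvinyl)furan-2(5H)-one
Conditions: Pd(PPh3)4 (5 mol %), CuI (10 mol %), dioxane, 80 °C; aq. KF work-up
Reagents that add atoms: none
Why: Stille coupling at an activated β-bromo enoate installs the masked bromoacetyl unit (C6, C5). Neutral conditions and a fluoride work-up keep the 2-ethoxydiene intact.

Step 12
Reactants: 19 3-{[(tert-butyldimethylsilyl)oxy]methyl}-4-(1-ethoxyvinyl)furan-2(5H)-one; 13 (S)-5-acetyl-2-methyl-2,3-dihydrofuran-2-carbaldehyde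
Product: 22 5-{[(2S)-5-acetyl-2-methyl-2,3-dihydrofuran-2-yl][(triethylsilyl)oxy]methyl}-3-{[(tert-butyldimethylsilyl)oxy]methyl}-4-(1-ethoxyvinyl)furan-2(5H)-one (C8/C9 mixture), via lithium furanolate 20 (not isolated), via lithium aldolate 21 (not isolated)
Conditions: LiN(SiMe3)2, THF, −78 °C; then 13, −78 °C; then Et3SiOTf, 2,6-lutidine, −78 °C
Reagents that add atoms: triethylsilyl trifluoromethanesulfonate, CC[Si](CC)(CC)OS(=O)(=O)C(F)(F)F
Why: Vinylogous aldol reaction of a lithium 2-furanolate: deprotonation at C8 gives the aromatic anion 20, which adds through C8 (C11 is blocked) to the aldehyde much faster than to the conjugated ketone. Alkoxide 21 is silylated cold, before retro-aldol or β-elimination can set in. C8 and C9 form as mixtures, which is acceptable because both become trigonal in step 19.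

Step 13
Reactants: 22 5-{[(2S)-5-acetyl-2-methyl-2,3-dihydrofuran-2-yl][(triethylsilyl)oxy]methyl}-3-{[(tert-butyldimethylsilyl)oxy]methyl}-4-(1-ethoxyvinyl)furan-2(5H)-one
Product: 24 4-(2-bromoacetyl)-5-{[(2S)-5-acetyl-2-methyl-2,3-dihydrofuran-2-yl][(triethylsilyl)oxy]methyl}-3-{[(tert-butyldimethylsilyl)oxy]methyl}furan-2(5H)-one (C8/C9 mixture), via bromo hemiketal 23 (not isolated)
Conditions: NBS (1.05 equiv), NaHCO3, THF–H2O (4:1), 0 °C
Reagents that add atoms: N-bromosuccinimide, O=C1CCC(=O)N1Br; water, O
Why: Electrophilic bromination of an α-alkoxyvinyl group in wet THF: bromine adds at the terminal carbon, water at the oxocarbenium carbon, and hemiketal 23 loses ethanol to give the α-bromo ketone regiospecifically. The ring enol ether is deactivated by its acetyl group and should not react.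

Step 14
Reactants: 24 4-(2-bromoacetyl)-5-{[(2S)-5-acetyl-2-methyl-2,3-dihydrofuran-2-yl][(triethylsilyl)oxy]methyl}-3-{[(tert-butyldimethylsilyl)oxy]methyl}furan-2(5H)-one
Product: 27 (4S,10S) ten-membered β-hydroxy ketone (C4 carbinol, C6 ketone, C9 triethylsilyl ether, C13 tert-butyldimethylsilyl ether; C8/C9 mixture), via samarium enolate 25 (not isolated), via samarium aldolate 26 (not isolated)
Conditions: SmI2 (2.2 equiv, 0.1 M in THF) added over 1 h to 24 (0.002 M), THF, −78 °C; then sat. aq. NH4Cl, −78 °C
Reagents that add atoms: none
Why: Two equivalents of SmI2 (divalent samarium) reduce the C5–Br bond of the α-bromo ketone; bromide leaves and the oxygen-bound trivalent samarium enolate 25 (C5=C6) forms regiospecifically. The closest known reaction type is the SmI2-promoted intramolecular Reformatsky (aldol-type) macrocyclisation of α-halo carbonyl compounds, which is documented for medium rings and for ketone acceptors. C5 adds to the C4 ketone through a closed six-membered transition state in which the samarium on the enolate oxygen also binds the C4 carbonyl oxygen and the dihydrofuran oxygen, giving aldolate 26 and, after cold protonation, 27. The ten-membered carbocycle closes in a 10-exo-trig, enolendo mode (9-exo-trig counted through the ring oxygen), the C4 carbonyl being exocyclic to the new ring. The new C4 stereocentre is fixed by two elements: chelation holds the carbonyl oxygen syn to the ring oxygen, and the five-atom tether C5–C9 anchored at C10 can reach only the face of the dihydrofuran that carries C9, which with (10S) should give (4S). The step needs electron transfer to the C–Br bond in preference to the keto-butenolide, ring closure in preference to oligomerisation, and survival of the aldolate. These are served by the very fast loss of bromide, addition of the reductant to the dilute substrate so that no excess meets 26, the absence of HMPA, −78 °C throughout, and a silyl ether (not an acetate) at C13. The C9 silyloxy group and the C8 hydrogen are spectators, and either configuration at these centres is acceptable.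

Step 15
Reactants: 27 (4S,10S) ten-membered β-hydroxy ketone
Product: 29 (4S,6S,10S) 4,6-diol (C9 triethylsilyl ether, C13 tert-butyldimethylsilyl ether), via alkoxyborohydride 28 (not isolated)
Conditions: Me4NBH(OAc)3, MeCN–AcOH (5:1), −35 °C
Reagents that add atoms: none
Why: Evans–Saksena hydroxyl-directed reduction: the C4 hydroxyl exchanges onto boron (28) and delivers hydride to the C6 ketone from its own side of the ring, so the new C6–O bond should lie trans to C4–O (1,3-anti, 6S). The weakly hydridic reagent should not touch the lactone or add 1,4, and low temperature with limited acetic acid protects the enol ether.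

Step 16
Reactants: 29 (4S,6S,10S) 4,6-diol
Product: 30 (4S,6S,10S) C6 acetate (C4–OH free, C9 triethylsilyl ether, C13 tert-butyldimethylsilyl ether)
Conditions: Ac2O, pyridine, DMAP (cat.), CH2Cl2, 0 °C
Reagents that add atoms: acetic anhydride, CC(=O)OC(C)=O
Why: DMAP-catalysed acetylation of the secondary allylic alcohol; the tertiary C4 hydroxyl is not acylated at 0 °C. Capping C6–O at once prevents migration of the lactone acyl group to this oxygen.

Step 17
Reactants: 30 (4S,6S,10S) C6 acetate
Product: 31 (4S,6S,10S) C6 acetate with free hydroxyls at C4, C9 and C13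
Conditions: HF·pyridine, pyridine, THF, 0 °C → rt
Reagents that add atoms: none
Why: Fluoride cleavage of both silyl ethers under buffered, non-basic conditions. No C9 alkoxide forms, so vinylogous retro-aldol opening is avoided, and the medium is mild enough for the enol ether and the tertiary allylic alcohol.

Step 18
Reactants: 31 (4S,6S,10S) C6 acetate with free hydroxyls at C4, C9 and C13
Product: 32 (4S,6S,10S) C6,C13 diacetate with free hydroxyls at C4 and C9
Conditions: AcCl (1.1 equiv), 2,4,6-collidine, CH2Cl2, −78 °C
Reagents that add atoms: acetyl chloride, CC(=O)Cl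
Why: Selective acylation of the primary allylic alcohol. The C9 hydroxyl is flanked by quaternary C10 and the C8 methine, and the C4 hydroxyl is tertiary, so both should stay free.

Step 19
Reactants: 32 (4S,6S,10S) C6,C13 diacetate with free hydroxyls at C4 and C9
Product: 34 target CNP0144020.1, via C9 mesylate 33 (not isolated)
Conditions: MsCl, Et3N, CH2Cl2, −20 °C; then DBU, −20 → 0 °C
Reagents that add atoms: none
Why: Mesylation of the remaining secondary alcohol (sulfene pathway) followed by E1cB elimination: base removes the γ-proton C8–H and the dienolate expels mesylate, a far better leaving group than the C13 acetate. The ring allows only the geometry with C10 cis to C7, and both C8/C9 diastereomers converge because C8 is planar in the dienolate.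

## Compound list

1 | (S)-linalool, (3S)-3,7-dimethylocta-1,6-dien-3-ol | C=C[C@@](C)(O)CCC=C(C)C | starting material
2 | (4S)-4-hydroxy-4-methylhex-5-enal | C=C[C@@](C)(O)CCC=O | intermediate
3 | (5S)-5-methyl-5-vinyltetrahydrofuran-2-ol (anomer mixture) | C=C[C@]1(C)CCC(O)O1 | intermediate
4 | (S)-5-methyl-5-vinyldihydrofuran-2(3H)-one | C=C[C@]1(C)CCC(=O)O1 | intermediate
5 | (S)-2-methyl-5-oxotetrahydrofuran-2-carbaldehyde | O=C[C@]1(C)CCC(=O)O1 | intermediate
6 | (S)-5-(hydroxymethyl)-5-methyldihydrofuran-2(3H)-one | OC[C@]1(C)CCC(=O)O1 | intermediate
7 | (S)-5-methyl-5-{[(triethylsilyl)oxy]methyl}dihydrofuran-2(3H)-one | CC[Si](CC)(CC)OC[C@]1(C)CCC(=O)O1 | intermediate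
8 | potassium enolate of 7 | CC[Si](CC)(CC)OC[C@]1(C)CC=C([O-])O1.[K+] | intermediate
9 | diphenyl (S)-5-methyl-5-{[(triethylsilyl)oxy]methyl}-4,5-dihydrofuran-2-yl phosphate | CC[Si](CC)(CC)OC[C@]1(C)CC=C(OP(=O)(Oc2ccccc2)Oc2ccccc2)O1 | intermediate
10 | tributyl(1-ethoxyvinyl)stannane | CCOC(=C)[Sn](CCCC)(CCCC)CCCC | starting material
11 | (S)-5-(1-ethoxyvinyl)-2-methyl-2-{[(triethylsilyl)oxy]methyl}-2,3-dihydrofuran | CC[Si](CC)(CC)OC[C@]1(C)CC=C(C(=C)OCC)O1 | intermediate
12 | (S)-1-[5-(hydroxymethyl)-5-methyl-4,5-dihydrofuran-2-yl]ethan-1-one | OC[C@]1(C)CC=C(C(C)=O)O1 | intermediate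
13 | (S)-5-acetyl-2-methyl-2,3-dihydrofuran-2-carbaldehyde | O=C[C@]1(C)CC=C(C(C)=O)O1 | intermediate
14 | tetronic acid, furan-2,4(3H,5H)-dione | O=C1CC(=O)CO1 | starting material
15 | N-[(4-bromo-2-oxo-2,5-dihydrofuran-3-yl)methylene]-N-methylmethanaminium bromide | C[N+](C)=CC1=C(Br)COC1=O.[Br-] | intermediate
16 | 4-bromo-2-oxo-2,5-dihydrofuran-3-carbaldehyde | O=CC1=C(Br)COC1=O | intermediate
17 | 4-bromo-3-(hydroxymethyl)furan-2(5H)-one | OCC1=C(Br)COC1=O | intermediate
18 | 4-bromo-3-{[(tert-butyldimethylsilyl)oxy]methyl}furan-2(5H)-one | CC(C)(C)[Si](C)(C)OCC1=C(Br)COC1=O | intermediate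
19 | 3-{[(tert-butyldimethylsilyl)oxy]methyl}-4-(1-ethoxyvinyl)furan-2(5H)-one | CCOC(=C)C1=C(CO[Si](C)(C)C(C)(C)C)C(=O)OC1 | intermediate
20 | lithium 3-{[(tert-butyldimethylsilyl)oxy]methyl}-4-(1-ethoxyvinyl)furan-2-olate | CCOC(=C)c1coc([O-])c1CO[Si](C)(C)C(C)(C)C.[Li+] | intermediate
21 | lithium C9 alkoxide of the vinylogous aldol adduct of 19 and 13 (C8/C9 mixture) | CCOC(=C)C1=C(CO[Si](C)(C)C(C)(C)C)C(=O)OC1C([O-])[C@]2(C)CC=C(C(C)=O)O2.[Li+] | intermediate
22 | 5-{[(2S)-5-acetyl-2-methyl-2,3-dihydrofuran-2-yl][(triethylsilyl)oxy]methyl}-3-{[(tert-butyldimethylsilyl)oxy]methyl}-4-(1-ethoxyvinyl)furan-2(5H)-one (C8/C9 mixture) | CCOC(=C)C1=C(CO[Si](C)(C)C(C)(C)C)C(=O)OC1C(O[Si](CC)(CC)CC)[C@]2(C)CC=C(C(C)=O)O2 | intermediate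
23 | 2-bromo-1-ethoxy-1-hydroxyethyl hemiketal of 24 | CCOC(O)(CBr)C1=C(CO[Si](C)(C)C(C)(C)C)C(=O)OC1C(O[Si](CC)(CC)CC)[C@]2(C)CC=C(C(C)=O)O2 | intermediate
24 | 4-(2-bromoacetyl)-5-{[(2S)-5-acetyl-2-methyl-2,3-dihydrofuran-2-yl][(triethylsilyl)oxy]methyl}-3-{[(tert-butyldimethylsilyl)oxy]methyl}furan-2(5H)-one (C8/C9 mixture; key-step precursor) | CC(C)(C)[Si](C)(C)OCC1=C(C(=O)CBr)C(C(O[Si](CC)(CC)CC)[C@]2(C)CC=C(O2)C(C)=O)OC1=O | intermediate
25 | diiodosamarium enolate (C5=C6) of 24 | CC(C)(C)[Si](C)(C)OCC1=C(C(=C)O[Sm](I)I)C(C(O[Si](CC)(CC)CC)[C@]2(C)CC=C(O2)C(C)=O)OC1=O | intermediate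
26 | diiodosamarium C4 alkoxide of 27 | CC(C)(C)[Si](C)(C)OCC1=C2C(C(O[Si](CC)(CC)CC)[C@]3(C)CC=C(O3)[C@@](C)(O[Sm](I)I)CC2=O)OC1=O | intermediate
27 | (4S,10S) ten-membered β-hydroxy ketone: C4 carbinol, C6 ketone, C9–OSiEt3, C13–OSi(t-Bu)Me2 (C8/C9 mixture; key-step product) | CC(C)(C)[Si](C)(C)OCC1=C2C(C(O[Si](CC)(CC)CC)[C@]3(C)CC=C(O3)[C@@](C)(O)CC2=O)OC1=O | intermediate
28 | tetramethylammonium C4-alkoxy(diacetoxy)borohydride of 27 | CC(C)(C)[Si](C)(C)OCC1=C2C(C(O[Si](CC)(CC)CC)[C@]3(C)CC=C(O3)[C@@](C)(O[BH-](OC(C)=O)OC(C)=O)CC2=O)OC1=O.C[N+](C)(C)C | intermediate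
29 | (4S,6S,10S) 4,6-diol, C9–OSiEt3, C13–OSi(t-Bu)Me2 | CC(C)(C)[Si](C)(C)OCC1=C2C(C(O[Si](CC)(CC)CC)[C@]3(C)CC=C(O3)[C@@](C)(O)C[C@@H]2O)OC1=O | intermediate
30 | (4S,6S,10S) C6 acetate, C4–OH, C9–OSiEt3, C13–OSi(t-Bu)Me2 | CC(C)(C)[Si](C)(C)OCC1=C2C(C(O[Si](CC)(CC)CC)[C@]3(C)CC=C(O3)[C@@](C)(O)C[C@@H]2OC(C)=O)OC1=O | intermediate
31 | (4S,6S,10S) C6 acetate with free C4, C9 and C13 hydroxyls | OCC1=C2C(C(O)[C@]3(C)CC=C(O3)[C@@](C)(O)C[C@@H]2OC(C)=O)OC1=O | intermediate
32 | (4S,6S,10S) C6,C13 diacetate with free C4 and C9 hydroxyls | CC(=O)OCC1=C2C(C(O)[C@]3(C)CC=C(O3)[C@@](C)(O)C[C@@H]2OC(C)=O)OC1=O | intermediate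
33 | C9 methanesulfonate of 32 | CC(=O)OCC1=C2C(C(OS(C)(=O)=O)[C@]3(C)CC=C(O3)[C@@](C)(O)C[C@@H]2OC(C)=O)OC1=O | intermediate
34 | CNP0144020.1, (4S,6S,10S), C10 cis to C7 across C8=C9 | CC(=O)OCC1=C2/C(=C\[C@]3(C)CC=C(O3)[C@@](C)(O)C[C@@H]2OC(C)=O)OC1=O | target

## Step count and least certain steps

Total: 19 steps. Longest linear sequence: 15 steps from 1 (steps 1–7 and 12–19). The butenolide branch from 14 is 4 steps (8–11).

**Step 14 (key step).**
- What may go wrong:
  - Electron transfer into the keto-butenolide π-system in place of, or after, C–Br reduction. This would lead to reductive opening of the lactone at C8–O or loss of the C13 silyloxy group.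
  - Internal proton transfer from the acidic C8–H to the enolate carbon. This quenches the enolate, and the dienolate so formed can also expel the C9 silyloxy group.
  - Oligomerisation, or retro-aldol opening of the aldolate on warming.
  - Erosion of C4 selectivity if the chelate is not maintained.
- Fallback: a polar closure of the same bond that needs neither a basic enolate nor a soluble reductant. It sets out from 24. Zinc and Me3SiCl in MeCN–Et2O should give the trimethylsilyl enol ether F1 by reductive silylation of the α-bromo ketone. MgBr2·OEt2 in dilute CH2Cl2 at −78 °C should then effect a chelation-controlled Mukaiyama aldol macrocyclisation onto the C4 ketone. After a mild desilylating work-up this returns to the route at 27.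

**Step 5 (with step 6).**
- What may go wrong: hydrolytic reversion or self-condensation of the five-membered ketene acetal phosphate, and slow oxidative addition.
- Fallback: it sets out from 7. Addition of CH2=C(OEt)Li (from ethyl vinyl ether and t-BuLi) at −78 °C should give the ethoxyvinyl hemiketal F2. Dehydration with MsCl and Et3N should give 11, which is hydrolysed to 12 as in step 6.

**Step 12.**
- What may go wrong: reversion or β-elimination of the aldolate before it is silylated, incomplete silylation of the hindered alkoxide, and proton exchange with the methyl ketone.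
- Fallback: a Lewis-acid aldol in place of the lithium aldol. It sets out from 18 and 13. Et3SiOTf and i-Pr2NEt in CH2Cl2 should convert 18 in situ into the 2-silyloxyfuran F3. This should add to the aldehyde in a vinylogous Mukaiyama aldol with silyl transfer to give the bromo butenolide adduct F4. Stille coupling of F4 with 10 returns to the route at 22.

**Step 15.**
- What may go wrong: poor facial selectivity if exchange at the tertiary C4 hydroxyl is slow and undirected reduction takes over, and acid-promoted addition to the enol ether.
- Fallback: it sets out from 27. Undirected reduction (NaBH4, CeCl3·7H2O, −78 °C) is expected to occur from the outer face and give mainly the C6-epimeric diol F5. Mitsunobu esterification (AcOH, PPh3, DIAD) inverts C6 and returns to the route at 30. Any 6S diol formed simply continues through step 16.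

**Step 19.**
- What may go wrong: competing sulfonylation of the C4 hydroxyl, loss of the C13 acetate through the dienolate or by vinylogous elimination from C6–H, and formation of the wrong alkene isomer.
- Fallback: the order is changed so that the acetate is introduced last. It sets out from 30. Brief HF·pyridine at 0 °C should remove only the triethylsilyl group to give the C9 alcohol F6. MsCl and Et3N, then DBU, should give the enol lactone F7 with C13 still silylated. HF·pyridine should then give the C13 alcohol F8, and Ac2O with pyridine returns to the route at 34.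

**Step 8.**
- What may go wrong: O-activation outrunning C-formylation, so that only the 4-bromo butenolide forms, and decomposition of the very electrophilic bromo aldehyde on aqueous work-up.
- Fallback: it sets out from 14. Condensation with DMF dimethyl acetal should give the enaminone F9. Oxalyl bromide should convert F9 into 15, which is hydrolysed to 16, returning to the route there.

## Further compounds

F1 | step 14 | trimethylsilyl enol ether (C5=C6) derived from 24 | CC(C)(C)[Si](C)(C)OCC1=C(C(=C)O[Si](C)(C)C)C(C(O[Si](CC)(CC)CC)[C@]2(C)CC=C(O2)C(C)=O)OC1=O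
F2 | step 5 | (5S)-2-(1-ethoxyvinyl)-5-methyl-5-{[(triethylsilyl)oxy]methyl}tetrahydrofuran-2-ol | CC[Si](CC)(CC)OC[C@]1(C)CCC(O)(C(=C)OCC)O1
F3 | step 12 | 4-bromo-3-{[(tert-butyldimethylsilyl)oxy]methyl}-2-[(triethylsilyl)oxy]furan | CC[Si](CC)(CC)Oc1occ(Br)c1CO[Si](C)(C)C(C)(C)C
F4 | step 12 | 5-{[(2S)-5-acetyl-2-methyl-2,3-dihydrofuran-2-yl][(triethylsilyl)oxy]methyl}-4-bromo-3-{[(tert-butyldimethylsilyl)oxy]methyl}furan-2(5H)-one | CC(C)(C)[Si](C)(C)OCC1=C(Br)C(OC1=O)C(O[Si](CC)(CC)CC)[C@]2(C)CC=C(C(C)=O)O2
F5 | step 15 | (4S,6R,10S) 4,6-diol, C6 epimer of 29 | CC(C)(C)[Si](C)(C)OCC1=C2C(C(O[Si](CC)(CC)CC)[C@]3(C)CC=C(O3)[C@@](C)(O)C[C@H]2O)OC1=O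
F6 | step 19 | (4S,6S,10S) C6 acetate with free C4 and C9 hydroxyls and C13 silyl ether | CC(C)(C)[Si](C)(C)OCC1=C2C(C(O)[C@]3(C)CC=C(O3)[C@@](C)(O)C[C@@H]2OC(C)=O)OC1=O
F7 | step 19 | C13 tert-butyldimethylsilyl ether analogue of 34 | CC(C)(C)[Si](C)(C)OCC1=C2/C(=C\[C@]3(C)CC=C(O3)[C@@](C)(O)C[C@@H]2OC(C)=O)OC1=O
F8 | step 19 | C13 alcohol analogue of 34 | OCC1=C2/C(=C\[C@]3(C)CC=C(O3)[C@@](C)(O)C[C@@H]2OC(C)=O)OC1=O
F9 | step 8 | 3-[(dimethylamino)methylene]furan-2,4(3H,5H)-dione | CN(C)C=C1C(=O)COC1=O
A1 | alternative 1 | ten-membered alkylidene butenolide with C10 tertiary carbinol and C3/C4 acetonide | CC(=O)OCC1=C2/C(=C\[C@](O)(C)CC[C@H]3OC(C)(C)O[C@@]3(C)C[C@@H]2OC(C)=O)OC1=O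
A2 | alternative 1 | (E)-C9 iodomethylene butenolide with C10 methyl ketone side chain | I/C=C1\C([C@@H](OC(C)=O)C[C@]2(C)OC(C)(C)O[C@@H]2CCC(C)=O)=C(COC(C)=O)C(=O)O1
A3 | alternative 2 | 2-methyl-2-vinyl-2,3-dihydrofuran carrying the silylated C4–C6 chain | C=C[C@]1(C)CC=C(O1)[C@@](C)(O[Si](CC)(CC)CC)CCO[Si](C)(C)C(C)(C)C
A4 | alternative 2 | 2-methyl-2-vinylcyclopropyl ketone (cyclopropane configuration undefined) | C=CC1(C)CC1C(=O)[C@@](C)(O[Si](CC)(CC)CC)CCO[Si](C)(C)C(C)(C)C
A5 | alternative 3 | ten-membered C3 ketone with C8=C9 enol lactone and C10 silyl ether | CC(C)(C)[Si](C)(C)OCC1=C2/C(=C\[C@](O[Si](C)(C)C(C)(C)C)(C)CCC(=O)[C@@](C)(O[Si](CC)(CC)CC)C[C@@H]2O[Si](C)(C)C(C)(C)C)OC1=O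
A6 | alternative 3 | butenolide-fused cyclohexane with C3 vinyl carbinol and C9=C10 silyl enol ether (C3, C8 and enol ether geometry undefined) | C=CC1(O)[C@@](C)(O[Si](CC)(CC)CC)C[C@H](O[Si](C)(C)C(C)(C)C)C2=C(CO[Si](C)(C)C(C)(C)C)C(=O)OC12C=C(C)O[Si](C)(C)C(C)(C)C
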